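Counting heads is the pitfall: 4.00 equiv of second nucleophile against 1.10 equiv of first nucleophile gives the zero of the scale, not the amount of target.

    substrate + target ⇌ idle adduct, settled at all times (K1 = 13 L mol⁻¹)
    second nucleophile + intermediate → other capture product (k2 = 3.2 L mol⁻¹ s⁻¹)
    first nucleophile → decomposed reagent (k3 = 0.078 s⁻¹)
    substrate → intermediate (k4 = 1.7 s⁻¹)
    first nucleophile + intermediate → target (k5 = 13 L mol⁻¹ s⁻¹)
    crystals ⇌ target, rate k6*(cs6 - [target]) while solid is left; crystals form when [target] > cs6 (cs6 = 7.9 mM, k6 = 17 s⁻¹)

in all of them: second nucleophile 4.00 equiv; time 50 s
- red: substrate 0.21 M; first nucleophile 1.10 equiv; everything together at the start
- teal: substrate 0.21 M (fed, over 10 s); first nucleophile 1.10 equiv; all else is in the flask from the start; the feed brings no volume worth counting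
- green: substrate 0.21 M (in portions, 4, over 10 s); first nucleophile 1.10 equiv; first portion at the start, last at 10 s
- violet: substrate 0.21 M; first nucleophile 1.10 equiv (fed, over 10 s); all else is in the flask from the start; the feed brings no volume worth counting

- percent here means substrate units held: one idle adduct counts as two
- what is said of target includes crystals and idle adduct
- crystals is a solid; its amount is given per volume of the solution
- in an amount of target, one idle adduct counts as one target
- run time (red): 50 s

1. which flask leads in amount of target, in percent of the substrate charged ("all alike" within 1.5 percentage points) (red / teal / green / violet / all alike)
2. how much target is there at the end, in percent of the substrate charged: red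
3. how much target is there at the end, in percent of the substrate charged: teal
4. how much target is there at the end, in percent of the substrate charged: green
5. how much target is there at the end, in percent of the substrate charged: violet

Two equally reactive nucleophiles, the statistical case, would give 21.6 % target. The reckoning moves off that zero with the selectivity factor S, the capture constant of first nucleophile over that of second, which is 4.06. With B and D the two nucleophiles at the moment of capture, intermediate becomes target with the share S·B/(S·B+D), and this reckoning sets crystals and idle adduct aside.

At the charges of red that share is 52.8 %. This reckoning sets the decay of first nucleophile aside in red because the substrate half-life of 0.41 s is far shorter than the 8.9 s of first nucleophile. Both nucleophiles are consumed, however, so reading the share at the midpoint of capture gives 47.4 % for red.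

In teal and green the middle of the substrate dose lies at 5.00 s, when decay by itself leaves B at 0.745 on the same scale. The opening share is then 43.1 %, and the midpoint reading gives 36.7 % for teal and 36.7 % for green.

In violet the median capture comes roughly one substrate half-life plus one intermediate half-life after the start, at 0.666 s. The feed has then brought B to 0.0732, which gives 6.92 % for violet. The reckoning therefore puts red ahead.

The forecast also names red, with 46 % for red, 36 % for teal, 37 % for green and 11 % for violet, and its ground for the last is “Violet is worst because most of the intermediate forms before much first nucleophile is present”. It stands above this reckoning for violet and below it for red.

The simulation puts red ahead, with 46.0 % for red, 36.2 % for teal, 36.5 % for green and 8.23 % for violet.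

Red and violet have come to rest in target: at 500 s red still shows 46.0 % and violet 8.23 %. In red, intermediate stands at 0 % at 50.0 s, so S of 4.06 has no more capture to divide there. What still moves in red is first nucleophile, from 1.1 % of its charge to 0 %, while decomposed reagent goes from 0.132 M to 0.134 M.

For the neighbour of violet charged with 1.60 equiv of second nucleophile, the same reckoning puts the median capture at 1.05 s and B at 0.116, and S gives 22.7 %. The simulated neighbour holds 22.9 %.

The constants are invented; the run is a simulation.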